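## Retrosynthetic overview

1. The target comes from acetylation/desilylation of a 20‑silyloxy spiro enol ether, made by lactol dehydration of a half‑reduced 9α,13‑epoxy‑15,16‑olide; that spiro‑lactone comes from oxa‑Michael closure of the 9α‑OH onto a Δ13‑butenolide, itself from singlet‑oxygen [4+2] oxidation of a 3‑furyl side chain.
2. The side chain comes from 2‑(3‑furyl)ethyl Grignard addition to the C9 ketone of a tricyclic keto‑lactone; the C17 methyl comes from enolate methylation at C8.
3. Key disconnection: rings A and B are made together by an intramolecular Diels–Alder reaction (C3–C4 and C5–C10 bonds). The dienophile is a (5R)‑3‑methylbutenolide (the future 19,6‑lactone), the diene carries C20, and the single C6 stereocentre sets C4, C5 and C10.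
4. The triene comes from CrCl2/NiCl2 coupling of a butenolide aldehyde (from (R)‑epichlorohydrin, the only chiral starting material) with a (2E)‑2‑bromodienyl silyl ether (from 4‑bromofuran‑2(5H)‑one).
5. Ring order: butenolide (lactone ring) → rings A + B in one step → 9,13‑oxolane (spiro ring) → 2,3‑dihydrofuran.

Assumption: positions in the polycyclic compounds use labdane numbering (C1–C10 decalin, C17 on C8, C18/C19 on C4, C20 on C10, C11–C16 side chain; α below, β above the decalin; TBS = tert‑butyldimethylsilyl), and the coupling product and the cycloadduct are carried as C9 epimers because that centre is oxidised afterwards.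

## Route

Step 1
Reactants: 1 (R)-epichlorohydrin
Product: 3 (2R)-2-(but-3-en-1-yl)oxirane, via chlorohydrin 2 (not isolated)
Conditions: allylMgCl, CuI (cat.), THF, −40 °C; then NaOH, H2O, rt
Reagents that add atoms: allylmagnesium chloride, C=CC[Mg]Cl
Why: Copper‑catalysed Grignard opening of the epoxide at its unsubstituted carbon followed by Williamson‑type ring closure of the chlorohydrin rebuilds a terminal epoxide without touching the stereocentre, which stays R and becomes C6 of the target.

Step 2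
Reactants: 3 (2R)-2-(but-3-en-1-yl)oxirane; 4 2-(phenylsulfanyl)propanoic acid
Product: 6 (5R)-5-(but-3-en-1-yl)-3-methyl-3-(phenylsulfanyl)oxolan-2-one, via hydroxy acid 5 (not isolated)
Conditions: 4, LiN(i-Pr)2 (LDA, 2.2 equiv), THF, 0 °C; then 3, 0 °C → rt; aq. HCl; TsOH (cat.), PhMe, 80 °C
Reagents that add atoms: none
Why: The carboxylic acid dianion opens the terminal epoxide at CH2 (SN2) and acid‑catalysed lactonisation closes the γ‑lactone, so the future C6 centre is carried over unchanged while the new C3 centre is a mixture that is destroyed in step 3.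

Step 3
Reactants: 6 (5R)-5-(but-3-en-1-yl)-3-methyl-3-(phenylsulfanyl)oxolan-2-one
Product: 8 (5R)-5-(but-3-en-1-yl)-3-methylfuran-2(5H)-one, via sulfoxide 7 (not isolated)
Conditions: mCPBA (1.0 equiv), CH2Cl2, −78 °C; then PhMe, 110 °C
Reagents that add atoms: none
Why: Chemoselective S‑oxidation at low temperature followed by thermal syn‑elimination of the sulfoxide (sulfoxide pyrolysis) gives the conjugated endocyclic butenolide, and the γ‑centre is untouched because no base is present.

Step 4
Reactants: 8 (5R)-5-(but-3-en-1-yl)-3-methylfuran-2(5H)-one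
Product: 9 3-[(2R)-4-methyl-5-oxo-2,5-dihydrofuran-2-yl]propanal
Conditions: OsO4 (2 mol %), NaIO4, 2,6-lutidine, dioxane–H2O, rt
Reagents that add atoms: sodium periodate (oxygen source, relayed by catalytic OsO4), [Na+].[O-]I(=O)(=O)=O
Why: Lemieux–Johnson oxidative cleavage takes the electron‑rich monosubstituted alkene much faster than the electron‑poor trisubstituted butenolide alkene, and the buffered medium does not epimerise the γ‑centre.

Step 5
Reactants: 10 4-bromofuran-2(5H)-one
Product: 12 (2E)-2-bromopenta-2,4-dien-1-ol, via lactol 11 (not isolated)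
Conditions: DIBAL-H (i-Bu2AlH), PhMe, −78 °C; then Ph3P=CH2 (from Ph3PCH3Br, KN(SiMe3)2), THF, −78 °C → rt
Reagents that add atoms: methylenetriphenylphosphorane, C=P(c1ccccc1)(c1ccccc1)c1ccccc1
Why: Half‑reduction of the butenolide gives the lactol, whose ring‑opened cis‑4‑hydroxy‑enal form undergoes Wittig methylenation, so the ring geometry is transferred to the diene (CH2OH cis to the vinyl group, Br trans, 2E).

Step 6
Reactants: 12 (2E)-2-bromopenta-2,4-dien-1-ol
Product: 13 {[(2E)-2-bromopenta-2,4-dien-1-yl]oxy}(tert-butyl)dimethylsilane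
Conditions: TBSCl, imidazole, DMF, 0 °C
Reagents that add atoms: tert-butyldimethylsilyl chloride, CC(C)(C)[Si](C)(C)Cl
Why: Standard silylation of the primary allylic alcohol gives an ether that survives the chromium, thermal, enolate, Grignard and hydride steps and is removed last with fluoride.

Step 7
Reactants: 9 3-[(2R)-4-methyl-5-oxo-2,5-dihydrofuran-2-yl]propanal; 13 {[(2E)-2-bromopenta-2,4-dien-1-yl]oxy}(tert-butyl)dimethylsilane
Product: 14 (5R)-5-[(4E)-4-(TBS-oxymethyl)-3-hydroxyhepta-4,6-dien-1-yl]-3-methylfuran-2(5H)-one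
Conditions: CrCl2 (4 equiv), NiCl2 (2 mol %), DMSO, rt
Reagents that add atoms: none
Why: Nozaki–Hiyama–Kishi coupling adds the alkenylchromium species to the aldehyde with retention of alkene geometry and without touching the base‑sensitive butenolide, and the new carbinol centre (C9) is left uncontrolled because it is oxidised in step 9.

Step 8
Reactants: 14 (5R)-5-[(4E)-4-(TBS-oxymethyl)-3-hydroxyhepta-4,6-dien-1-yl]-3-methylfuran-2(5H)-one
Product: 15 20-(TBS-oxy)-9ξ-hydroxy-11,12,13,14,15,16,17-heptanorlabd-1-en-19,6β-olide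
Conditions: PhMe (0.005 M), BHT, 180 °C, sealed tube
Reagents that add atoms: none
Why: In this thermal intramolecular Diels–Alder reaction the C6 centre forces the diene onto the butenolide face that carries the C7 tether (setting C4 and C5), and the planar lactone is expected to allow only the lactone‑exo arrangement, which with the tether on the outside (E) position of the diene and CH2OTBS inside gives the trans‑decalin with C20 cis to C19 (10β).

Step 9
Reactants: 15 20-(TBS-oxy)-9ξ-hydroxy-11,12,13,14,15,16,17-heptanorlabd-1-en-19,6β-olide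
Product: 16 20-(TBS-oxy)-9-oxo-11,12,13,14,15,16,17-heptanorlabd-1-en-19,6β-olide
Conditions: Dess–Martin periodinane, CH2Cl2, rt
Reagents that add atoms: none
Why: Dess–Martin oxidation of the hindered secondary alcohol converges both C9 epimers on one ketone and leaves the silyl ether, lactone and alkene alone.

Step 10
Reactants: 16 20-(TBS-oxy)-9-oxo-11,12,13,14,15,16,17-heptanorlabd-1-en-19,6β-olide
Product: 17 20-(TBS-oxy)-9-oxo-11,12,13,14,15,16,17-heptanorlabdan-19,6β-olide
Conditions: H2 (1 atm), Pd/C, EtOAc, rt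
Reagents that add atoms: none
Why: Heterogeneous catalytic hydrogenation saturates the cis‑disubstituted C1=C2 alkene while the hindered ketone, the lactone and the silyl ether are inert.

Step 11
Reactants: 17 20-(TBS-oxy)-9-oxo-11,12,13,14,15,16,17-heptanorlabdan-19,6β-olide
Product: 19 20-(TBS-oxy)-9-oxo-11,12,13,14,15,16-hexanorlabdan-19,6β-olide, via lithium enolate 18 (not isolated)
Conditions: LiN(i-Pr)2 (LDA, 1.1 equiv), THF, −78 °C; then MeI, −78 → −20 °C
Reagents that add atoms: iodomethane, CI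
Why: Enolate alkylation can only occur at C8 (C10 is quaternary, the lactone has no α‑hydrogen), and methylation takes the α face because the β face is blocked by the syn‑axial C20 and O6, giving the equatorial 8α‑methyl, which is also the thermodynamic epimer.

Step 12
Reactants: 19 20-(TBS-oxy)-9-oxo-11,12,13,14,15,16-hexanorlabdan-19,6β-olide; 20 3-(2-bromoethyl)furan
Product: 22 20-(TBS-oxy)-9α-hydroxy-15,16-epoxylabda-13(16),14-dien-19,6β-olide, via Grignard reagent 21 (not isolated)
Conditions: 20, Mg, THF, rt; then 19, LaCl3·2LiCl (1 equiv), THF, −78 → 0 °C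
Reagents that add atoms: none
Why: Lanthanide‑assisted Grignard 1,2‑addition (which suppresses enolisation at C8) from the equatorial direction, away from the syn‑axial H5α and H7α that block the axial α face, gives the equatorial C11 and the axial 9α‑OH as in the marrubiin series.

Step 13
Reactants: 22 20-(TBS-oxy)-9α-hydroxy-15,16-epoxylabda-13(16),14-dien-19,6β-olide
Product: 24 20-(TBS-oxy)-9α-hydroxylabd-13-ene-19,6β:15,16-diolide, via hydroxybutenolide 23 (not isolated)
Conditions: O2, rose bengal, hν (visible), i-Pr2NEt, CH2Cl2, −78 °C; then NaBH4, EtOH, 0 °C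
Reagents that add atoms: dioxygen (as singlet oxygen), O=O
Why: Singlet‑oxygen [4+2] cycloaddition to the furan gives an endoperoxide that the hindered base opens regioselectively (Kornblum–DeLaMare) to the 16‑hydroxy‑15,16‑olide, and borohydride reduces its masked aldehyde so that relactonisation gives the Δ13‑butenolide without creating a stereocentre.

Step 14
Reactants: 24 20-(TBS-oxy)-9α-hydroxylabd-13-ene-19,6β:15,16-diolide
Product: 25 (13R)-20-(TBS-oxy)-9α,13-epoxylabdane-19,6β:15,16-diolide
Conditions: DBU, PhMe, 60 °C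
Reagents that add atoms: none
Why: This reversible 5‑exo oxa‑Michael addition of the tertiary 9α‑OH to the butenolide runs under equilibrating conditions, where the spiro epimer with the larger C14–C15 carbonyl arm on the C10 side and C16 facing the C17 methyl (13R) is expected to predominate, and the minor 13‑epimer is separated and re‑subjected.

Step 15
Reactants: 25 (13R)-20-(TBS-oxy)-9α,13-epoxylabdane-19,6β:15,16-diolide
Product: 26 (13R)-20-(TBS-oxy)-9α,13:15,16-diepoxy-15ξ-hydroxylabdan-19,6β-olide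
Conditions: DIBAL-H (i-Bu2AlH, 1.1 equiv), CH2Cl2, −78 °C
Reagents that add atoms: none
Why: One equivalent of DIBAL‑H at low temperature half‑reduces the unhindered spiro‑γ‑lactone (carbonyl flanked by CH2) to the lactol in preference to the 19,6‑lactone, whose carbonyl sits on the quaternary C4 under the axial C20 group.

Step 16
Reactants: 26 (13R)-20-(TBS-oxy)-9α,13:15,16-diepoxy-15ξ-hydroxylabdan-19,6β-olide
Product: 28 (13R)-20-(TBS-oxy)-9α,13:15,16-diepoxylabd-14-en-19,6β-olide, via mesylate 27 (not isolated)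
Conditions: MsCl, Et3N (excess), CH2Cl2, −20 → 40 °C
Reagents that add atoms: none
Why: Mesylation of the lactol and base‑induced elimination toward C14, the only carbon with a β‑hydrogen, gives the cyclic enol ether under basic conditions that avoid ionisation at C13.

Step 17
Reactants: 28 (13R)-20-(TBS-oxy)-9α,13:15,16-diepoxylabd-14-en-19,6β-olide
Product: 30 (13R)-20-acetoxy-9α,13:15,16-diepoxylabd-14-en-19,6β-olide, via alcohol 29 (not isolated)
Conditions: Bu4NF, AcOH, THF, 0 °C → rt; then Ac2O, Et3N, DMAP, rt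
Reagents that add atoms: acetic anhydride, CC(=O)OC(C)=O
Why: Buffered fluoride desilylation avoids acid (which would aromatise the spiro enol ether to a furan) and the primary alcohol is acetylated in the same flask before it can attack the neighbouring lactone.

## Compound list

1 | (R)-epichlorohydrin, (2R)-2-(chloromethyl)oxirane | ClC[C@H]1CO1 | starting material
2 | (2R)-1-chlorohex-5-en-2-ol (magnesium alkoxide in the flask) | ClC[C@H](O)CCC=C | intermediate
3 | (2R)-2-(but-3-en-1-yl)oxirane | C=CCC[C@@H]1CO1 | intermediate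
4 | 2-(phenylsulfanyl)propanoic acid (racemic) | CC(Sc1ccccc1)C(=O)O | starting material
5 | (4R)-4-hydroxy-2-methyl-2-(phenylsulfanyl)oct-7-enoic acid (C2 epimers) | C=CCC[C@@H](O)CC(C)(Sc1ccccc1)C(=O)O | intermediate
6 | (5R)-5-(but-3-en-1-yl)-3-methyl-3-(phenylsulfanyl)oxolan-2-one (C3 epimers) | C=CCC[C@@H]1CC(C)(Sc2ccccc2)C(=O)O1 | intermediate
7 | (5R)-5-(but-3-en-1-yl)-3-methyl-3-(phenylsulfinyl)oxolan-2-one | C=CCC[C@@H]1CC(C)(S(=O)c2ccccc2)C(=O)O1 | intermediate
8 | (5R)-5-(but-3-en-1-yl)-3-methylfuran-2(5H)-one | C=CCC[C@@H]1C=C(C)C(=O)O1 | intermediate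
9 | 3-[(2R)-4-methyl-5-oxo-2,5-dihydrofuran-2-yl]propanal | O=CCC[C@@H]1C=C(C)C(=O)O1 | intermediate
10 | 4-bromofuran-2(5H)-one | O=C1C=C(Br)CO1 | starting material
11 | 4-bromo-2,5-dihydrofuran-2-ol | OC1C=C(Br)CO1 | intermediate
12 | (2E)-2-bromopenta-2,4-dien-1-ol (Br trans, CH2OH cis to the vinyl group) | C=C/C=C(\CO)Br | intermediate
13 | {[(2E)-2-bromopenta-2,4-dien-1-yl]oxy}(tert-butyl)dimethylsilane | C=C/C=C(\CO[Si](C)(C)C(C)(C)C)Br | intermediate
14 | (5R)-5-[(4E)-4-({[tert-butyl(dimethyl)silyl]oxy}methyl)-3-hydroxyhepta-4,6-dien-1-yl]-3-methylfuran-2(5H)-one (both carbinol epimers) | C=C/C=C(\CO[Si](C)(C)C(C)(C)C)C(O)CC[C@@H]1C=C(C)C(=O)O1 | intermediate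
15 | 20-(TBS-oxy)-9ξ-hydroxy-11,12,13,14,15,16,17-heptanorlabd-1-en-19,6β-olide (trans-decalin, 5α-H, 10β-CH2OTBS, 4α-CH3, lactone on the β face) | CC(C)(C)[Si](C)(C)OC[C@@]12C=CC[C@]3(C)C(=O)O[C@H](CCC1O)[C@H]23 | intermediate
16 | 20-(TBS-oxy)-9-oxo-11,12,13,14,15,16,17-heptanorlabd-1-en-19,6β-olide | CC(C)(C)[Si](C)(C)OC[C@@]12C=CC[C@]3(C)C(=O)O[C@H](CCC1=O)[C@H]23 | intermediate
17 | 20-(TBS-oxy)-9-oxo-11,12,13,14,15,16,17-heptanorlabdan-19,6β-olide | CC(C)(C)[Si](C)(C)OC[C@@]12CCC[C@]3(C)C(=O)O[C@H](CCC1=O)[C@H]23 | intermediate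
18 | lithium 8(9)-enolate of 17 | CC(C)(C)[Si](C)(C)OC[C@@]12CCC[C@]3(C)C(=O)O[C@H](CC=C1O[Li])[C@H]23 | intermediate
19 | 20-(TBS-oxy)-9-oxo-11,12,13,14,15,16-hexanorlabdan-19,6β-olide (8α-methyl, 8β-H) | CC(C)(C)[Si](C)(C)OC[C@@]12CCC[C@]3(C)C(=O)O[C@H](C[C@@H](C)C1=O)[C@H]23 | intermediate
20 | 3-(2-bromoethyl)furan | BrCCc1ccoc1 | starting material
21 | [2-(furan-3-yl)ethyl]magnesium bromide | Br[Mg]CCc1ccoc1 | intermediate
22 | 20-(TBS-oxy)-9α-hydroxy-15,16-epoxylabda-13(16),14-dien-19,6β-olide (20-silyloxymarrubiin) | CC(C)(C)[Si](C)(C)OC[C@@]12CCC[C@]3(C)C(=O)O[C@H](C[C@@H](C)[C@]1(O)CCc1ccoc1)[C@H]23 | intermediate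
23 | 20-(TBS-oxy)-9α,16ξ-dihydroxylabd-13-ene-19,6β:15,16-diolide | CC(C)(C)[Si](C)(C)OC[C@@]12CCC[C@]3(C)C(=O)O[C@H](C[C@@H](C)[C@]1(O)CCC1=CC(=O)OC1O)[C@H]23 | intermediate
24 | 20-(TBS-oxy)-9α-hydroxylabd-13-ene-19,6β:15,16-diolide | CC(C)(C)[Si](C)(C)OC[C@@]12CCC[C@]3(C)C(=O)O[C@H](C[C@@H](C)[C@]1(O)CCC1=CC(=O)OC1)[C@H]23 | intermediate
25 | (13R)-20-(TBS-oxy)-9α,13-epoxylabdane-19,6β:15,16-diolide | CC(C)(C)[Si](C)(C)OC[C@@]12CCC[C@]3(C)C(=O)O[C@H](C[C@@H](C)[C@]14CC[C@]1(CC(=O)OC1)O4)[C@H]23 | intermediate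
26 | (13R)-20-(TBS-oxy)-9α,13:15,16-diepoxy-15ξ-hydroxylabdan-19,6β-olide | CC(C)(C)[Si](C)(C)OC[C@@]12CCC[C@]3(C)C(=O)O[C@H](C[C@@H](C)[C@]14CC[C@]1(CC(O)OC1)O4)[C@H]23 | intermediate
27 | 15-O-methanesulfonate of 26 | CC(C)(C)[Si](C)(C)OC[C@@]12CCC[C@]3(C)C(=O)O[C@H](C[C@@H](C)[C@]14CC[C@]1(CC(OS(C)(=O)=O)OC1)O4)[C@H]23 | intermediate
28 | (13R)-20-(TBS-oxy)-9α,13:15,16-diepoxylabd-14-en-19,6β-olide | CC(C)(C)[Si](C)(C)OC[C@@]12CCC[C@]3(C)C(=O)O[C@H](C[C@@H](C)[C@]14CC[C@]1(C=COC1)O4)[C@H]23 | intermediate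
29 | (13R)-20-hydroxy-9α,13:15,16-diepoxylabd-14-en-19,6β-olide | OC[C@@]12CCC[C@]3(C)C(=O)O[C@H](C[C@@H](C)[C@]14CC[C@]1(C=COC1)O4)[C@H]23 | intermediate
30 | (13R)-20-acetoxy-9α,13:15,16-diepoxylabd-14-en-19,6β-olide (CNP0218619.1) | CC(=O)OC[C@@]12CCC[C@]3(C)C(=O)O[C@H](C[C@@H](C)[C@]14CC[C@]1(C=COC1)O4)[C@H]23 | target

## Step count and risks

Total: 17 steps. Longest linear sequence: 15 steps (steps 1–4 and 7–17); steps 5–6 make the diene fragment.

**Step 8 (cycloaddition).** This is the least certain step. Two quaternary carbons form at once on a trisubstituted dienophile, so about 180 °C is needed, where a [1,5]‑hydrogen shift from the inside CH2OTBS group can compete. The trans ring fusion rests on the argument that the lactone‑endo arrangement is sterically blocked; any leakage through it gives the cis‑fused C10 epimer.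
Fallback: make the C4 quaternary centre after the cycloaddition and not in it. It sets out from 3 and comes back at 15. Epoxide 3 is opened with the dianion of (phenylsulfanyl)acetic acid to give (4R)-4-hydroxy-2-(phenylsulfanyl)oct-7-enoic acid F1, which is lactonised to (5R)-5-(but-3-en-1-yl)-3-(phenylsulfanyl)oxolan-2-one F2. mCPBA gives the sulfoxide (5R)-5-(but-3-en-1-yl)-3-(phenylsulfinyl)oxolan-2-one F3, whose thermolysis gives (5R)-5-(but-3-en-1-yl)furan-2(5H)-one F4. OsO4/NaIO4 cleavage gives 3-[(2R)-5-oxo-2,5-dihydrofuran-2-yl]propanal F5, and CrCl2/NiCl2 coupling with 13 gives the 3‑unsubstituted triene F6. Its disubstituted dienophile is more reactive and has no methyl group under the diene in the lactone‑exo arrangement, so it should close at 110–130 °C to the 4α‑H tricyclic lactone F7. LiN(i-Pr)2 (2.2 equiv) converts F7 into the dilithium alkoxide–lactone enolate F8. Iodomethane then alkylates C4 on the α face, the only one open because the lactone bridge holds C19 on the β face, which gives 15.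

**Step 12 (side‑chain addition to the C9 ketone).** The ketone lies between a quaternary and a tertiary carbon, so enolisation can win. The axial CH2OTBS group next to the carbonyl is larger than the methyl of the marrubiin precedent and may push the nucleophile to the α face, giving the 9‑epimer.
Fallback: form the C9–C11 bond first and the C11–C12 bond second. It sets out from 19 and comes back at 22. Dimethylsulfoxonium methylide (Me3S(O)I, NaH, DMSO) adds reversibly and delivers the methylene group equatorially, giving the spiro‑epoxide 9α,11-epoxy-20-(TBS-oxy)-12,13,14,15,16-pentanorlabdan-19,6β-olide F9. CuI‑catalysed opening of F9 at C11 with (furan-3-ylmethyl)magnesium chloride gives 22.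

**Step 14 (spirocyclisation, C13).** The two faces of the butenolide differ only through remote contacts with C1 and C17, so the 13R/13S ratio may be close to 1:1 and recycling of the wrong epimer may be slow.
Fallback: use the C20 hydroxyl as an internal directing group. It sets out from 24 and comes back at 25. HF·pyridine removes the silyl group to give 9α,20-dihydroxylabd-13-ene-19,6β:15,16-diolide F10. In toluene with catalytic DBU the free 20‑OH can hydrogen‑bond the butenolide carbonyl and hold the C14–C15 arm on the C10 side during ring closure, giving (13R)-20-hydroxy-9α,13-epoxylabdane-19,6β:15,16-diolide F11. TBSCl/imidazole then returns 25.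

## Further compounds

F1 | step 8 | (4R)-4-hydroxy-2-(phenylsulfanyl)oct-7-enoic acid (C2 epimers) | C=CCC[C@@H](O)CC(Sc1ccccc1)C(=O)O
F2 | step 8 | (5R)-5-(but-3-en-1-yl)-3-(phenylsulfanyl)oxolan-2-one (C3 epimers) | C=CCC[C@@H]1CC(Sc2ccccc2)C(=O)O1
F3 | step 8 | (5R)-5-(but-3-en-1-yl)-3-(phenylsulfinyl)oxolan-2-one | C=CCC[C@@H]1CC(S(=O)c2ccccc2)C(=O)O1
F4 | step 8 | (5R)-5-(but-3-en-1-yl)furan-2(5H)-one | C=CCC[C@@H]1C=CC(=O)O1
F5 | step 8 | 3-[(2R)-5-oxo-2,5-dihydrofuran-2-yl]propanal | O=CCC[C@@H]1C=CC(=O)O1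
F6 | step 8 | (5R)-5-[(4E)-4-({[tert-butyl(dimethyl)silyl]oxy}methyl)-3-hydroxyhepta-4,6-dien-1-yl]furan-2(5H)-one (both carbinol epimers) | C=C/C=C(\CO[Si](C)(C)C(C)(C)C)C(O)CC[C@@H]1C=CC(=O)O1
F7 | step 8 | 20-(TBS-oxy)-9ξ-hydroxy-11,12,13,14,15,16,17,18-octanorlabd-1-en-19,6β-olide (4α-H) | CC(C)(C)[Si](C)(C)OC[C@@]12C=CC[C@@H]3C(=O)O[C@H](CCC1O)[C@H]23
F8 | step 8 | dilithium 9-alkoxide and C4 lactone enolate of F7 | CC(C)(C)[Si](C)(C)OC[C@@]12C=CCC3=C(O[Li])O[C@H](CCC1O[Li])[C@H]23
F9 | step 12 | 9α,11-epoxy-20-(TBS-oxy)-12,13,14,15,16-pentanorlabdan-19,6β-olide | CC(C)(C)[Si](C)(C)OC[C@@]12CCC[C@]3(C)C(=O)O[C@H](C[C@@H](C)[C@]14CO4)[C@H]23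
F10 | step 14 | 9α,20-dihydroxylabd-13-ene-19,6β:15,16-diolide | OC[C@@]12CCC[C@]3(C)C(=O)O[C@H](C[C@@H](C)[C@]1(O)CCC1=CC(=O)OC1)[C@H]23
F11 | step 14 | (13R)-20-hydroxy-9α,13-epoxylabdane-19,6β:15,16-diolide | OC[C@@]12CCC[C@]3(C)C(=O)O[C@H](C[C@@H](C)[C@]14CC[C@]1(CC(=O)OC1)O4)[C@H]23
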